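## Structural features

The target is a germacranolide: a ten-membered carbocycle (C1–C10) with two Z trisubstituted olefins, C1=C10 and C4=C5, carrying methyl groups on C10 and C4, and a γ-lactone trans-fused across C6–C7 (oxygen on C6, carbonyl C12, C11 on C7). Three stereocentres stand side by side on the ring (C6, C7 and the acetoxy carbon C8), the fully substituted C11 (hydroxyl and chloromethyl) adjoins C7 on the lactone, and the second acetoxy carbon C2 is isolated on the far side of the ring; the configuration is (2S,6R,7R,8R,11S). Fragile points are the allylic C–O bonds at C2 and C6 (ionisation and transannular reactions under acid), the tertiary chlorohydrin, which closes to the 11,13-epoxide with base, and the 8-oxygen, which is γ to C12 just as the 6-oxygen is, so that lactone closure can go either way. The real difficulty is the ten-membered ring with two Z trisubstituted alkenes, together with the remote C2 centre. The key step exploits the 1,5-relation of the oxygenated carbons C8 and C2 across C9–C10(Me)=C1: taking C10 and C1 out as propyne leaves C8 and C2 joined through C9 as the 1,3-dicarbonyl unit of an eight-membered ring, and the ring-expanded product is a (2Z,8Z)-cyclodeca-2,8-diene-1,5-dione (lowest locants, C2=O as position 1 and C8=O as position 5). Two properties of that eight-membered dione shape the plan: its in-ring enol is ring-cis, so the enol hydroxyl and the remaining carbonyl point apart and cannot chelate, and its two enols (towards C2 or towards C8) would lead to constitutionally different enediones. The enol is therefore locked as the C2 silyl enol ether before irradiation. Both ketones of the enedione are reduced late, so C8 and C2 are the stereocentres that need most care.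

## Logic of the disconnections

30 ⇒ 29. The two acetate C–O bonds are cut last, because acetates survive neither enolate chemistry nor peroxide anions. The forward step must acylate two secondary hydroxyls and leave the tertiary C11 hydroxyl alone.

29 ⇒ 28 ⇒ 27 ⇒ 26. The C13–Cl bond and then the C11–O bond are cut, going back through the spiro-epoxide 27 to the methylene lactone 26. This turns the quaternary C11 into a trigonal carbon whose faces are differentiated by the C7 substituents. The forward steps need a nucleophilic oxidant that ignores the two electron-rich ring olefins, oxygen delivery to the α face of C11, and chloride attack at C13 only.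

26 ⇒ 23. The C11=C13 bond is cut, removing one carbon and leaving a plain lactone. The forward step needs a lactone enolate, so C2 and C8 must carry base-stable silyl ethers.

23 ⇒ 21 (through 22). The lactone C12–O bond is cut to a methyl ester and a C6 silyl ether. Because the C8 oxygen is also γ to C12, the forward step demands that C6 alone is unmasked: a triethylsilyl ether on C6 against tert-butyldimethylsilyl ethers on C2 and C8.

21 ⇒ 20 ⇒ 19 ⇒ 18 ⇒ 17. The C2–H and C8–H bonds (and the silyl groups) are cut, returning both carbinols to ketones. C8 must be reduced first and selectively (saturated ketone against enone, Felkin–Anh control from C7). C2 has no neighbouring stereocentre and needs reagent control, of the sense opposite to that which C8 would need, which is why the two reductions are separate.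

17 ⇒ 13 + 14. The C9–C10 and C1–C2 bonds are cut and C9–C2 is re-formed: a two-carbon ring contraction to the eight-membered dione and propyne. This removes the ten-membered ring, one trisubstituted Z olefin and two skeletal bonds at once. The forward step must react through the C2 enol and bond the methyl-bearing alkyne carbon to C9.

13 ⇒ 12 ⇒ 11. The C2 carbonyl is taken back to a carbinol and the C4=C5 bond is cut by retro-metathesis. Ring closure at the hydroxy ketone stage avoids the extended, chelated enol of an open-chain 1,3-diketone, which holds the two olefins apart. The forward step needs an eight-membered ring closure onto a 1,1-disubstituted olefin.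

11 ⇒ 8 + 10. The C9–C2 bond is cut as an aldol. The nucleophile is placed on the methyl ketone 8, whose methyl group is the only easily enolised site. The opposite polarity would need the enolate of a β,γ-unsaturated methyl ketone, which forms at the doubly activated allylic CH2 and not at the methyl group.

8 ⇒ 7 ⇒ 6. The C8–C9 bond is cut to a thioester and a methyl-metal reagent, and the thioester back to the imide. The forward steps must spare the C12 methyl ester and the C7 stereocentre, hence a thiolate and an organozinc.

6 ⇒ 5 ⇒ 3 + 4. The C6–C7 bond is cut as an auxiliary-controlled syn-aldol, which sets both stereocentres from which all others are derived. The forward step must enolise the imide and not the ester, and add 1,2 to acrolein.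

3 ⇒ 1 + 2 and 10 ⇒ 9. The N-acyl bond and the aldehyde oxidation level are cut back to commercial materials.

## Other disconnections considered

Alternative 1: The cut is C5–C6 together with the lactone C12–O bond. In the forward step the open-chain alkenyl iodide A1 (iodine on C5, aldehyde at C6, methyl ester at C12, chlorohydrin at C11, silyl ethers on C2 and C8) is treated with CrCl2 and catalytic NiCl2. The alkenylchromium adds to the aldehyde (Nozaki–Hiyama–Kishi) and the C6 alkoxide lactonises to A2.
- In its favour: one operation closes the ring and the lactone with every oxidation state final, and the reaction type is established for medium rings. A2 is the same compound as 28, so only two steps would remain after ring closure, against ten after the key step of the chosen plan. On mechanistic precedent and on late-stage economy it is the better plan.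
- Against it: C6 is created in the macrocyclisation under substrate control only. C7 of A1 is an α-formyl centre flanked by two oxygenated carbons and can epimerise or eliminate. A1 needs four stereocentres, including the quaternary C11, and both Z trisubstituted olefins to be built in an open chain.
- Comparison: the chosen plan fixes C6 and C7 by an auxiliary before any ring exists and obtains both Z olefins from ring constraints, but it pays with an unprecedented key step and two late ketone reductions. Overall step counts should be similar.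

Alternative 2: The cut is the C4=C5 double bond, traced back to the eleven-membered sulfone A3 with sulfur bridging C4 and C5. In the forward step A3 is halogenated in situ (CBr2F2, KOH on Al2O3), undergoes 1,3-elimination and loses SO2 (Ramberg–Bäcklund) to give the diene A4.
- In its favour: an eleven-membered sulfide ring is easier to close than a ten-membered carbocycle. All four carbinol centres (C2, C6, C7, C8) would be set by reagent control before ring formation, which is better than the chosen plan for C2 and C8. C13 is already in place, so no methylenation is needed.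
- Against it: nothing enforces the Z geometry of the new trisubstituted C4=C5 bond in a ten-membered ring. The strongly basic heterogeneous conditions sit next to allylic ethers. After A4 the route still needs two ether cleavages, oxidation of C12, lactonisation, epoxidation, chloride opening, desilylation and acetylation, the longest endgame of the four plans.
- Comparison: it is equal to the chosen plan in using known reactivity for every other step and better in precedent for the ring-forming step. It is weaker in olefin geometry, which the chosen plan secures through the eight-membered ring and the cyclobutene.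

Alternative 3: The cut is C7–C8. In the forward step the bromomethyl butenolide aldehyde A5 is treated with zinc or CrCl2. The allylmetal adds through C7 to the C8 aldehyde (intramolecular Barbier reaction), closing the ring and leaving the exocyclic methylene lactone in A6.
- In its favour: ring, C7, C8 and the C11=C13 unit arise in one operation. Silylation of A6 would give 26, so the plan joins the chosen route four steps from the end. This avoids the lactone enolate chemistry and is better in late-stage economy.
- Against it: two stereocentres are made in the macrocyclisation. C7 trans to C6 is plausible, but C8 depends on a ten-membered transition state. The C8 aldehyde of A5 has C9 between the formyl group and C10=C1 and is prone to conjugation. A5 needs C2 and C6 set independently, five atoms apart, and both Z olefins built in an open chain.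
- Comparison: both plans leave C8 to substrate control, the chosen one in a hydride reduction and this one in the ring closure. The chosen plan has C6 and C7 secured by the auxiliary; Alternative 3 has the better-precedented ring-forming step.

Key step: step 10

Remark on the chemistry: locants C1–C13 follow germacrane numbering of 30 throughout, and metal enolates, alkoxides and catalyst-bound species are treated as reactive forms of the numbered compounds, not as separate compounds.

## Route

Step 1
Reactants: 1 (4S)-4-benzyl-1,3-oxazolidin-2-one; 2 methyl 4-chloro-4-oxobutanoate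
Product: 3 methyl 4-[(4S)-4-benzyl-2-oxo-1,3-oxazolidin-3-yl]-4-oxobutanoate
Conditions: n-BuLi, THF, −78 °C; then 2, −78 → 0 °C
Reagents that add atoms: none
Why: N-acylation of the lithiated oxazolidinone; at −78 °C the acyl chloride is far more electrophilic than the methyl ester, so only the imide forms.

Step 2
Reactants: 3 succinate imide; 4 acrolein
Product: 5 methyl (3S,4R)-3-{[(4S)-4-benzyl-2-oxo-1,3-oxazolidin-3-yl]carbonyl}-4-hydroxyhex-5-enoate
Conditions: Bu2BOTf, iPr2NEt, CH2Cl2, −78 → 0 °C; 4, −78 → 0 °C; pH 7 buffer, MeOH, H2O2, 0 °C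
Reagents that add atoms: none
Why: Evans syn-aldol: only the imide α-CH2 (C7) is enolised, to the Z boron enolate, and acrolein adds 1,2 through a chair Zimmerman–Traxler transition state on the face away from the benzyl group, which sets C7 and C6 (syn). The crude aldol is silylated at once so that the γ-hydroxy ester does not lactonise.

Step 3
Reactants: 5 syn-aldol imide
Product: 6 methyl (3S,4R)-3-{[(4S)-4-benzyl-2-oxo-1,3-oxazolidin-3-yl]carbonyl}-4-[(triethylsilyl)oxy]hex-5-enoate
Conditions: Et3SiOTf, 2,6-lutidine, CH2Cl2, −78 °C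
Reagents that add atoms: triethylsilyl trifluoromethanesulfonate, CC[Si](CC)(CC)OS(=O)(=O)C(F)(F)F
Why: O-silylation with a silyl triflate is fast and non-basic, so neither retro-aldol nor lactonisation competes. Triethylsilyl is chosen because this ether must later be cleaved in the presence of two tert-butyldimethylsilyl ethers.

Step 4
Reactants: 6 silylated aldol imide
Product: 7 methyl (3S,4R)-3-[(ethylsulfanyl)carbonyl]-4-[(triethylsilyl)oxy]hex-5-enoate
Conditions: EtSH, n-BuLi, THF, 0 °C
Reagents that add atoms: ethanethiol, CCS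
Why: Thiolate cleavage of the imide: the small, soft nucleophile attacks the exocyclic carbonyl even of a branched acyl group and releases the auxiliary for recovery. The methyl ester and the silyl ether are inert at 0 °C.

Step 5
Reactants: 7 thioester
Product: 8 methyl (3S,4R)-3-acetyl-4-[(triethylsilyl)oxy]hex-5-enoate
Conditions: MeZnI, PdCl2(PPh3)2 (5 mol %), toluene–THF, rt
Reagents that add atoms: methylzinc iodide, C[Zn]I
Why: Fukuyama coupling (oxidative addition into C–S, transmetalation, reductive elimination) forms C8–C9. The organozinc neither adds to the ester nor epimerises C7, and the product has its only unhindered enolisable site at C9.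

Step 6
Reactants: 9 3-methylbut-3-en-1-ol
Product: 10 3-methylbut-3-enal
Conditions: Dess–Martin periodinane, NaHCO3, CH2Cl2, 0 °C; used at once as a cold solution
Reagents that add atoms: none
Why: Buffered Dess–Martin oxidation stops at the aldehyde; the β,γ-unsaturated aldehyde is kept cold and used directly so that the olefin does not move into conjugation.

Step 7
Reactants: 8 methyl ketone; 10 3-methylbut-3-enal
Product: 11 methyl (3S,4R)-3-(3-hydroxy-5-methylhex-5-enoyl)-4-[(triethylsilyl)oxy]hex-5-enoate (both epimers at the new carbinol carbon C2)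
Conditions: (c-C6H11)2BCl, Et3N, Et2O, −78 → 0 °C; then 10, −78 °C; then MeOH, pH 7 buffer, H2O2, 0 °C
Reagents that add atoms: none
Why: Boron-mediated aldol: the dialkylboron chloride and amine enolise the methyl ketone on its methyl side (C9), and the enol borinate adds to the aldehyde to form C9–C2 with the oxidation pattern C8 ketone and C2 carbinol. The new carbinol centre is not controlled and is erased in step 9.

Step 8
Reactants: 11 aldol diene
Product: 12 methyl 2-[(1S,2R,3Z)-6-hydroxy-4-methyl-8-oxo-2-[(triethylsilyl)oxy]cyclooct-3-en-1-yl]acetate (both epimers at the carbinol carbon)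
Conditions: second-generation Grubbs catalyst RuCl2(=CHPh)(H2IMes)(PCy3) (10 mol %), CH2Cl2 (1 mM), reflux
Reagents that add atoms: none
Why: Ring-closing metathesis forms C4=C5 with loss of ethene; an eight-membered ring can hold only the Z olefin. The hydroxy ketone is used because it rotates freely, whereas an open-chain 1,3-diketone would sit in its extended chelated enol.

Step 9
Reactants: 12 cyclic hydroxy ketone
Product: 13 methyl 2-[(1S,2R,3Z)-4-methyl-6,8-dioxo-2-[(triethylsilyl)oxy]cyclooct-3-en-1-yl]acetate
Conditions: Dess–Martin periodinane, NaHCO3, CH2Cl2, 0 °C → rt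
Reagents that add atoms: none
Why: Dess–Martin oxidation converts β-hydroxy ketones cleanly into 1,3-diketones; both epimers of 12 converge on the cyclooct-5-ene-1,3-dione.

Step 10
Reactants: 13 cyclooctenedione; 14 propyne
Product: 17 methyl 2-[(1S,2R,3Z,7Z)-4,8-dimethyl-6,10-dioxo-2-[(triethylsilyl)oxy]cyclodeca-3,7-dien-1-yl]acetate, via C2 trimethylsilyl enol ether 15 (not isolated), via cyclobutene photoadduct 16 (not isolated)
Conditions: Me3SiCl, Et3N, CH2Cl2, 0 °C, then filter and evaporate; 14 (excess), MeCN, hν (λ > 300 nm, Pyrex), −40 °C; then Bu4NF, AcOH, THF, −78 → 0 °C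
Reagents that add atoms: none
Why: Proposed new method: silylation fixes the enol on the less hindered C2 oxygen (15), whose enone chromophore O=C8–C9=C2–OSi is excited at its n→π* band and, from the triplet, bonds C2 to the unsubstituted alkyne carbon to give an α-keto radical at C9 and the more substituted vinyl radical at C10, which combine to the cis-fused cyclobutene 16. Fluoride then frees the C2 alkoxide, and strain release drives retro-aldol cleavage of C9–C2 to the C2 enone and the C8 enolate, which acetic acid protonates at C9. The closest known reactions are the de Mayo reaction of cyclic 1,3-diketone enols or their enol derivatives with alkenes and the [2+2] photocycloaddition of cyclic enones to alkynes; their combination on an alkyne has not been shown. The four-membered ring closes by stepwise radical combination within the 1,4-diradical, and the ten-membered ring arises by fragmentation of the bicyclo[6.2.0] skeleton and not by an end-to-end closure, so no medium-ring entropy is paid. No lasting stereocentre is created: C2 and C9 of 16 vanish on fragmentation, and C6 and C7 are untouched because the work-up is buffered and cold. Three selectivities are needed: the enol regiochemistry is secured by 15, the Z geometry of C1=C10 is forced by the cyclobutene and not touched by the heterolytic ring opening, and the alkyne orientation (methyl-bearing carbon to C9) is only favoured, by the fully substituted C2 terminus and by diradical stability, not secured. Irradiation above 300 nm at low temperature and to partial conversion should limit twisting of the eight-membered enone and secondary photoreaction of the β,γ-unsaturated ketone in 16.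

Step 11
Reactants: 17 ten-membered enedione
Product: 18 methyl 2-[(1R,2R,3Z,7Z,10R)-10-hydroxy-4,8-dimethyl-6-oxo-2-[(triethylsilyl)oxy]cyclodeca-3,7-dien-1-yl]acetate
Conditions: NaBH4, MeOH–CH2Cl2 (1:1), −78 °C
Reagents that add atoms: none
Why: At −78 °C borohydride reduces the saturated C8 ketone much faster than the β,β-disubstituted enone. Hydride adds anti to C6 and past H7 (Felkin–Anh, C6 large, the acetate arm medium), which also places the new oxygen 1,3-anti to the C6 silyloxy group and gives (8R). The cold, neutral work-up keeps the γ-hydroxy ester open.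

Step 12
Reactants: 18 C8 alcohol
Product: 19 methyl 2-[(1R,2R,3Z,7Z,10R)-10-[(tert-butyldimethylsilyl)oxy]-4,8-dimethyl-6-oxo-2-[(triethylsilyl)oxy]cyclodeca-3,7-dien-1-yl]acetate
Conditions: t-BuMe2SiOTf, 2,6-lutidine, CH2Cl2, −78 °C
Reagents that add atoms: tert-butyldimethylsilyl trifluoromethanesulfonate, CC(C)(C)[Si](C)(C)OS(=O)(=O)C(F)(F)F
Why: Immediate silylation blocks closure of the C8 hydroxyl onto the C12 ester (an 8,12-lactone). At −78 °C with lutidine the alcohol reacts far faster than the enone enolises.

Step 13
Reactants: 19 C8-protected enone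
Product: 20 methyl 2-[(1R,2R,3Z,6S,7Z,10R)-10-[(tert-butyldimethylsilyl)oxy]-6-hydroxy-4,8-dimethyl-2-[(triethylsilyl)oxy]cyclodeca-3,7-dien-1-yl]acetate
Conditions: (R)-Me-CBS [(3aR)-1-methyl-3,3-diphenyltetrahydro-1H,3H-pyrrolo[1,2-c][1,3,2]oxazaborole] (1 equiv), catecholborane, toluene, −78 °C
Reagents that add atoms: none
Why: Corey–Bakshi–Shibata reduction gives 1,2-reduction of the enone under reagent control, which is needed because C2 has no neighbouring stereocentre. With the alkenyl carbon C1 as the large group and C3 as the small one, the (R)-catalyst delivers hydride to give the (2S)-alcohol.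

Step 14
Reactants: 20 C2 allylic alcohol
Product: 21 methyl 2-[(1R,2R,3Z,6S,7Z,10R)-6,10-bis[(tert-butyldimethylsilyl)oxy]-4,8-dimethyl-2-[(triethylsilyl)oxy]cyclodeca-3,7-dien-1-yl]acetate
Conditions: t-BuMe2SiOTf, 2,6-lutidine, CH2Cl2, −78 °C
Reagents that add atoms: tert-butyldimethylsilyl trifluoromethanesulfonate, CC(C)(C)[Si](C)(C)OS(=O)(=O)C(F)(F)F
Why: Standard silylation; C2 and C8 now carry base-stable ethers for the enolate step, and both are more robust than the C6 triethylsilyl ether.

Step 15
Reactants: 21 tris-silyl ether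
Product: 23 (2S,6R,7S,8R)-2,8-bis[(tert-butyldimethylsilyl)oxy]germacra-1(10)Z,4Z-dien-12,6-olide, via hydroxy ester 22 (not isolated)
Conditions: PPTS, MeOH–CH2Cl2, 0 °C → rt; then PPTS, toluene, 50 °C
Reagents that add atoms: none
Why: Mild acid methanolysis removes the triethylsilyl ether and leaves the secondary tert-butyldimethylsilyl ethers. Only the C6 hydroxyl is then free, and it closes 5-exo onto the methyl ester to the trans-fused 6,12-lactone.

Step 16
Reactants: 23 lactone
Product: 26 (2S,6R,7S,8R)-2,8-bis[(tert-butyldimethylsilyl)oxy]germacra-1(10)Z,4Z,11(13)-trien-12,6-olide, via Mannich base 24 (not isolated), via trimethylammonium iodide 25 (not isolated)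
Conditions: LiN(iPr)2, THF, −78 °C; CH2=NMe2+ I−, −78 → 0 °C; then MeI, CH2Cl2–MeOH, rt; then aq. NaHCO3, rt
Reagents that add atoms: N,N-dimethylmethyleneiminium iodide (Eschenmoser's salt), C=[N+](C)C.[I-]
Why: Mannich methylenation: the lactone enolate (no leaving group on C7, so it is stable) is aminomethylated at C11, and quaternisation followed by mild base eliminates trimethylamine. The C11 configuration of 24 is irrelevant.

Step 17
Reactants: 26 α-methylene lactone
Product: 27 (2S,6R,7S,8R,11R)-2,8-bis[(tert-butyldimethylsilyl)oxy]-11,13-epoxygermacra-1(10)Z,4Z-dien-12,6-olide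
Conditions: t-BuOOH, DBU, CH2Cl2, 0 °C → rt
Reagents that add atoms: tert-butyl hydroperoxide, CC(C)(C)OO
Why: Weitz–Scheffer epoxidation: the peroxide anion adds only to C13 of the electron-poor olefin and leaves the two ring olefins alone. The resulting enolate closes the O–C11 bond on the α face, the side of H7 and away from the silyloxy-bearing C8 on C7.

Step 18
Reactants: 27 spiro-epoxide
Product: 28 (2S,6R,7S,8R,11S)-2,8-bis[(tert-butyldimethylsilyl)oxy]-13-chloro-11-hydroxygermacra-1(10)Z,4Z-dien-12,6-olide
Conditions: LiCl, AcOH, THF, rt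
Reagents that add atoms: lithium chloride, [Li+].[Cl-]
Why: Chloride opens the acid-activated epoxide by SN2 at the primary C13. The C11–O bond (tertiary and α to the carbonyl) is not broken, so C11 keeps its configuration.

Step 19
Reactants: 28 bis-silyl chlorohydrin
Product: 29 (2S,6R,7R,8R,11S)-13-chloro-2,8,11-trihydroxygermacra-1(10)Z,4Z-dien-12,6-olide
Conditions: HF·pyridine, pyridine, THF, 0 °C → rt
Reagents that add atoms: none
Why: Fluoride under buffered acidic conditions removes both silyl ethers; the chlorohydrin cannot reclose to the epoxide and the 8-hydroxyl does not translactonise without base.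

Step 20
Reactants: 29 triol
Product: 30 (2S,6R,7R,8R,11S)-2,8-diacetoxy-13-chloro-11-hydroxygermacra-1(10)Z,4Z-dien-12,6-olide (target)
Conditions: Ac2O, pyridine, 4-(dimethylamino)pyridine (cat.), CH2Cl2, 0 °C
Reagents that add atoms: acetic anhydride, CC(=O)OC(C)=O
Why: Acylation of the two secondary hydroxyls; the tertiary C11 hydroxyl, hindered and deactivated by the lactone carbonyl, should not react at 0 °C with limited anhydride.

## Compound list

1 | (4S)-4-benzyl-1,3-oxazolidin-2-one | O=C1N[C@@H](Cc2ccccc2)CO1 | starting material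
2 | methyl 4-chloro-4-oxobutanoate | COC(=O)CCC(Cl)=O | starting material
3 | methyl 4-[(4S)-4-benzyl-2-oxo-1,3-oxazolidin-3-yl]-4-oxobutanoate | COC(=O)CCC(=O)N1C(=O)OC[C@@H]1Cc1ccccc1 | intermediate
4 | acrolein (prop-2-enal) | C=CC=O | starting material
5 | methyl (3S,4R)-3-{[(4S)-4-benzyl-2-oxo-1,3-oxazolidin-3-yl]carbonyl}-4-hydroxyhex-5-enoate | O=C(N1C(=O)OC[C@@H]1Cc1ccccc1)[C@@H](CC(=O)OC)[C@H](O)C=C | intermediate
6 | methyl (3S,4R)-3-{[(4S)-4-benzyl-2-oxo-1,3-oxazolidin-3-yl]carbonyl}-4-[(triethylsilyl)oxy]hex-5-enoate | O=C(N1C(=O)OC[C@@H]1Cc1ccccc1)[C@@H](CC(=O)OC)[C@H](O[Si](CC)(CC)CC)C=C | intermediate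
7 | methyl (3S,4R)-3-[(ethylsulfanyl)carbonyl]-4-[(triethylsilyl)oxy]hex-5-enoate | CCSC(=O)[C@@H](CC(=O)OC)[C@H](O[Si](CC)(CC)CC)C=C | intermediate
8 | methyl (3S,4R)-3-acetyl-4-[(triethylsilyl)oxy]hex-5-enoate | CC(=O)[C@@H](CC(=O)OC)[C@H](O[Si](CC)(CC)CC)C=C | intermediate
9 | 3-methylbut-3-en-1-ol | CC(=C)CCO | starting material
10 | 3-methylbut-3-enal | CC(=C)CC=O | intermediate
11 | methyl (3S,4R)-3-(3-hydroxy-5-methylhex-5-enoyl)-4-[(triethylsilyl)oxy]hex-5-enoate (both carbinol epimers) | CC(=C)CC(O)CC(=O)[C@@H](CC(=O)OC)[C@H](O[Si](CC)(CC)CC)C=C | intermediate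
12 | methyl 2-[(1S,2R,3Z)-6-hydroxy-4-methyl-8-oxo-2-[(triethylsilyl)oxy]cyclooct-3-en-1-yl]acetate (both carbinol epimers) | OC1CC(=O)[C@@H](CC(=O)OC)[C@H](O[Si](CC)(CC)CC)/C=C(/C)C1 | intermediate
13 | methyl 2-[(1S,2R,3Z)-4-methyl-6,8-dioxo-2-[(triethylsilyl)oxy]cyclooct-3-en-1-yl]acetate | O=C1CC(=O)[C@@H](CC(=O)OC)[C@H](O[Si](CC)(CC)CC)/C=C(/C)C1 | intermediate
14 | propyne | CC#C | starting material
15 | methyl 2-[(1S,2R,3Z,6E)-4-methyl-8-oxo-2-[(triethylsilyl)oxy]-6-[(trimethylsilyl)oxy]cycloocta-3,6-dien-1-yl]acetate | C[Si](C)(C)O/C1=C/C(=O)[C@@H](CC(=O)OC)[C@H](O[Si](CC)(CC)CC)/C=C(/C)C1 | intermediate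
16 | methyl 2-[(3Z,5R,6S)-3,9-dimethyl-7-oxo-5-[(triethylsilyl)oxy]-1-[(trimethylsilyl)oxy]bicyclo[6.2.0]deca-3,9-dien-6-yl]acetate (cis ring fusion; C1 and C8 not controlled) | C[Si](C)(C)OC12C=C(C)C1C(=O)[C@@H](CC(=O)OC)[C@H](O[Si](CC)(CC)CC)/C=C(/C)C2 | intermediate
17 | methyl 2-[(1S,2R,3Z,7Z)-4,8-dimethyl-6,10-dioxo-2-[(triethylsilyl)oxy]cyclodeca-3,7-dien-1-yl]acetate | O=C1/C=C(/C)CC(=O)[C@@H](CC(=O)OC)[C@H](O[Si](CC)(CC)CC)/C=C(/C)C1 | intermediate
18 | methyl 2-[(1R,2R,3Z,7Z,10R)-10-hydroxy-4,8-dimethyl-6-oxo-2-[(triethylsilyl)oxy]cyclodeca-3,7-dien-1-yl]acetate | O=C1/C=C(/C)C[C@@H](O)[C@@H](CC(=O)OC)[C@H](O[Si](CC)(CC)CC)/C=C(/C)C1 | intermediate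
19 | methyl 2-[(1R,2R,3Z,7Z,10R)-10-[(tert-butyldimethylsilyl)oxy]-4,8-dimethyl-6-oxo-2-[(triethylsilyl)oxy]cyclodeca-3,7-dien-1-yl]acetate | O=C1/C=C(/C)C[C@@H](O[Si](C)(C)C(C)(C)C)[C@@H](CC(=O)OC)[C@H](O[Si](CC)(CC)CC)/C=C(/C)C1 | intermediate
20 | methyl 2-[(1R,2R,3Z,6S,7Z,10R)-10-[(tert-butyldimethylsilyl)oxy]-6-hydroxy-4,8-dimethyl-2-[(triethylsilyl)oxy]cyclodeca-3,7-dien-1-yl]acetate | O[C@@H]1/C=C(/C)C[C@@H](O[Si](C)(C)C(C)(C)C)[C@@H](CC(=O)OC)[C@H](O[Si](CC)(CC)CC)/C=C(/C)C1 | intermediate
21 | methyl 2-[(1R,2R,3Z,6S,7Z,10R)-6,10-bis[(tert-butyldimethylsilyl)oxy]-4,8-dimethyl-2-[(triethylsilyl)oxy]cyclodeca-3,7-dien-1-yl]acetate | CC(C)(C)[Si](C)(C)O[C@@H]1/C=C(/C)C[C@@H](O[Si](C)(C)C(C)(C)C)[C@@H](CC(=O)OC)[C@H](O[Si](CC)(CC)CC)/C=C(/C)C1 | intermediate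
22 | methyl 2-[(1S,2R,3Z,6S,7Z,10R)-6,10-bis[(tert-butyldimethylsilyl)oxy]-2-hydroxy-4,8-dimethylcyclodeca-3,7-dien-1-yl]acetate | CC(C)(C)[Si](C)(C)O[C@@H]1/C=C(/C)C[C@@H](O[Si](C)(C)C(C)(C)C)[C@@H](CC(=O)OC)[C@H](O)/C=C(/C)C1 | intermediate
23 | (2S,6R,7S,8R)-2,8-bis[(tert-butyldimethylsilyl)oxy]germacra-1(10)Z,4Z-dien-12,6-olide | CC(C)(C)[Si](C)(C)O[C@@H]1/C=C(/C)C[C@@H](O[Si](C)(C)C(C)(C)C)[C@@H]2[C@@H](/C=C(/C)C1)OC(=O)C2 | intermediate
24 | (2S,6R,7S,8R)-2,8-bis[(tert-butyldimethylsilyl)oxy]-13-(dimethylamino)germacra-1(10)Z,4Z-dien-12,6-olide (C11 epimers) | CC(C)(C)[Si](C)(C)O[C@@H]1/C=C(/C)C[C@@H](O[Si](C)(C)C(C)(C)C)[C@@H]2[C@@H](/C=C(/C)C1)OC(=O)C2CN(C)C | intermediate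
25 | trimethylammonium iodide of 24: (2S,6R,7S,8R)-2,8-bis[(tert-butyldimethylsilyl)oxy]-12-oxo-12,6-epoxygermacra-1(10)Z,4Z-dien-13-yl(trimethyl)azanium iodide (C11 epimers) | CC(C)(C)[Si](C)(C)O[C@@H]1/C=C(/C)C[C@@H](O[Si](C)(C)C(C)(C)C)[C@@H]2[C@@H](/C=C(/C)C1)OC(=O)C2C[N+](C)(C)C.[I-] | intermediate
26 | (2S,6R,7S,8R)-2,8-bis[(tert-butyldimethylsilyl)oxy]germacra-1(10)Z,4Z,11(13)-trien-12,6-olide | CC(C)(C)[Si](C)(C)O[C@@H]1/C=C(/C)C[C@@H](O[Si](C)(C)C(C)(C)C)[C@@H]2[C@@H](/C=C(/C)C1)OC(=O)C2=C | intermediate
27 | (2S,6R,7S,8R,11R)-2,8-bis[(tert-butyldimethylsilyl)oxy]-11,13-epoxygermacra-1(10)Z,4Z-dien-12,6-olide | CC(C)(C)[Si](C)(C)O[C@@H]1/C=C(/C)C[C@@H](O[Si](C)(C)C(C)(C)C)[C@@H]2[C@@H](/C=C(/C)C1)OC(=O)[C@]2(O3)C3 | intermediate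
28 | (2S,6R,7S,8R,11S)-2,8-bis[(tert-butyldimethylsilyl)oxy]-13-chloro-11-hydroxygermacra-1(10)Z,4Z-dien-12,6-olide | CC(C)(C)[Si](C)(C)O[C@@H]1/C=C(/C)C[C@@H](O[Si](C)(C)C(C)(C)C)[C@@H]2[C@@H](/C=C(/C)C1)OC(=O)[C@]2(O)CCl | intermediate
29 | (2S,6R,7R,8R,11S)-13-chloro-2,8,11-trihydroxygermacra-1(10)Z,4Z-dien-12,6-olide | O[C@@H]1/C=C(/C)C[C@@H](O)[C@@H]2[C@@H](/C=C(/C)C1)OC(=O)[C@]2(O)CCl | intermediate
30 | (2S,6R,7R,8R,11S)-2,8-diacetoxy-13-chloro-11-hydroxygermacra-1(10)Z,4Z-dien-12,6-olide (CNP0182971.4) | CC(=O)O[C@@H]1/C=C(/C)C[C@@H](OC(C)=O)[C@@H]2[C@@H](/C=C(/C)C1)OC(=O)[C@]2(O)CCl | target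

## Step count and least certain steps

Total: 20 steps. Longest linear sequence: 19 steps (steps 1–5 and 7–20); step 6 prepares the aldehyde 10 on a one-step side branch.

Step 10 (key step). Three processes are most likely to go wrong.
- Loss of regiocontrol: propyne may add in the reverse orientation, or the silyl group may settle on the C8 oxygen before irradiation. Either gives an isomeric enedione.
- Relaxation of the excited eight-membered enone by twisting about C9=C2 instead of cycloaddition, which leads to oligomers.
- Secondary photoreaction of the β,γ-unsaturated ketone in 16.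

The fallback replaces the photochemistry by a thermal, metal-catalysed two-carbon ring expansion. 13 is heated with 14 and catalytic [ReBr(CO)3(thf)]2 with an isocyanide ligand in toluene. This is a formal insertion of a terminal alkyne into the C–C bond of a cyclic 1,3-dicarbonyl compound, a reaction type established for cyclic β-keto esters. The metal enolate adds C9 to the internal alkyne carbon, the alkenylmetal closes on the less hindered C2 carbonyl, and the cyclobutenolate opens by the same retro-aldol cleavage. The fallback sets out from 13 and 14 and comes back at 17; it makes no new compound (entry F0).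

Step 8. The ruthenium alkylidene forms readily at the unhindered C5 vinyl group but may engage the 1,1-disubstituted olefin too slowly at the dilution an eight-membered ring needs, so dimerisation and oligomerisation through C5 can take over. The fallback is a relay ring closure that loads the catalyst at the hindered terminus instead.
- 4,4-Dimethoxybutan-2-one is olefinated with the ylide from hex-5-enyl(triphenyl)phosphonium bromide and NaN(SiMe3)2 to give 1,1-dimethoxy-3-methylnona-3,8-diene F1.
- Mild aqueous acid releases 3-methylnona-3,8-dienal F2.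
- The boron aldol of step 7 with 8 gives methyl (3S,4R)-3-(3-hydroxy-5-methylundeca-5,10-dienoyl)-4-[(triethylsilyl)oxy]hex-5-enoate F3.
- On metathesis of F3 the catalyst enters at the terminal vinyl group, expels cyclopentene to place the alkylidene on C4, and closes onto the C5 vinyl group.

It sets out from 8 and comes back at 12.

Step 11. Facial selectivity of hydride addition to the C8 ketone may be poor in the flexible ten-membered ring, and the new C8 hydroxyl may close onto the C12 ester before it is silylated. The fallback forms the 6,12-lactone first, so that C12 is no longer available and the fused lactone shields the β face of C8.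
- 17 is desilylated and lactonised (PPTS, MeOH, then toluene, 50 °C) to (6R,7S)-2,8-dioxogermacra-1(10)Z,4Z-dien-12,6-olide F4.
- NaBH4 at −78 °C attacks from the α face (the side of H7, away from C11) to give (6R,7R,8R)-8-hydroxy-2-oxogermacra-1(10)Z,4Z-dien-12,6-olide F5.
- Silylation gives (6R,7S,8R)-8-[(tert-butyldimethylsilyl)oxy]-2-oxogermacra-1(10)Z,4Z-dien-12,6-olide F6.
- The reduction of step 13 gives (2S,6R,7S,8R)-8-[(tert-butyldimethylsilyl)oxy]-2-hydroxygermacra-1(10)Z,4Z-dien-12,6-olide F7, and a second silylation gives 23.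

It sets out from 17 and comes back at 23.

Step 13. Diastereoselectivity may be low if the facial bias of the ring opposes the catalyst or if C1 and C3 are not told apart well enough. The fallback uses substrate-controlled reduction followed by stereoinversion.
- 19 is reduced with NaBH4 and CeCl3·7H2O (Luche), and the epimers are separated.
- The unwanted methyl 2-[(1R,2R,3Z,6R,7Z,10R)-10-[(tert-butyldimethylsilyl)oxy]-6-hydroxy-4,8-dimethyl-2-[(triethylsilyl)oxy]cyclodeca-3,7-dien-1-yl]acetate F8 is inverted by a Mitsunobu reaction with 4-nitrobenzoic acid.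
- This gives methyl 2-[(1R,2R,3Z,6S,7Z,10R)-10-[(tert-butyldimethylsilyl)oxy]-4,8-dimethyl-6-[(4-nitrobenzoyl)oxy]-2-[(triethylsilyl)oxy]cyclodeca-3,7-dien-1-yl]acetate F9, which is methanolysed (K2CO3, MeOH).

It sets out from 19 and comes back at 20.

Step 17. The peroxide-derived oxygen may be delivered to the β face of C11 (poor facial selectivity), or the peroxide anion may cleave the lactone. The fallback inverts the order of bond formation at C11, so that the same facial bias places carbon, not oxygen, on the β face.
- The enolate of 23 is hydroxylated with 2-(phenylsulfonyl)-3-phenyloxaziridine to (2S,6R,7S,8R)-2,8-bis[(tert-butyldimethylsilyl)oxy]-11-hydroxygermacra-1(10)Z,4Z-dien-12,6-olide F10 (either C11 epimer serves).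
- The dianion of F10 (LiN(iPr)2, 2.2 equiv) is trapped with formaldehyde to give (2S,6R,7S,8R,11R)-2,8-bis[(tert-butyldimethylsilyl)oxy]-11,13-dihydroxygermacra-1(10)Z,4Z-dien-12,6-olide F11.
- The primary hydroxyl alone is replaced by chloride with PPh3 and CCl4 (Appel).

It sets out from 23 and comes back at 28.

## Further compounds

F0 | step 10 | none | none
F1 | step 8 | 1,1-dimethoxy-3-methylnona-3,8-diene (E/Z mixture) | COC(OC)CC(C)=CCCCC=C
F2 | step 8 | 3-methylnona-3,8-dienal (E/Z mixture) | O=CCC(C)=CCCCC=C
F3 | step 8 | methyl (3S,4R)-3-(3-hydroxy-5-methylundeca-5,10-dienoyl)-4-[(triethylsilyl)oxy]hex-5-enoate (carbinol epimers, E/Z mixture) | C=CCCCC=C(C)CC(O)CC(=O)[C@@H](CC(=O)OC)[C@H](O[Si](CC)(CC)CC)C=C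
F4 | step 11 | (6R,7S)-2,8-dioxogermacra-1(10)Z,4Z-dien-12,6-olide | O=C1/C=C(/C)CC(=O)[C@@H]2[C@@H](/C=C(/C)C1)OC(=O)C2
F5 | step 11 | (6R,7R,8R)-8-hydroxy-2-oxogermacra-1(10)Z,4Z-dien-12,6-olide | O=C1/C=C(/C)C[C@@H](O)[C@@H]2[C@@H](/C=C(/C)C1)OC(=O)C2
F6 | step 11 | (6R,7S,8R)-8-[(tert-butyldimethylsilyl)oxy]-2-oxogermacra-1(10)Z,4Z-dien-12,6-olide | O=C1/C=C(/C)C[C@@H](O[Si](C)(C)C(C)(C)C)[C@@H]2[C@@H](/C=C(/C)C1)OC(=O)C2
F7 | step 11 | (2S,6R,7S,8R)-8-[(tert-butyldimethylsilyl)oxy]-2-hydroxygermacra-1(10)Z,4Z-dien-12,6-olide | O[C@@H]1/C=C(/C)C[C@@H](O[Si](C)(C)C(C)(C)C)[C@@H]2[C@@H](/C=C(/C)C1)OC(=O)C2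
F8 | step 13 | methyl 2-[(1R,2R,3Z,6R,7Z,10R)-10-[(tert-butyldimethylsilyl)oxy]-6-hydroxy-4,8-dimethyl-2-[(triethylsilyl)oxy]cyclodeca-3,7-dien-1-yl]acetate | O[C@H]1/C=C(/C)C[C@@H](O[Si](C)(C)C(C)(C)C)[C@@H](CC(=O)OC)[C@H](O[Si](CC)(CC)CC)/C=C(/C)C1
F9 | step 13 | methyl 2-[(1R,2R,3Z,6S,7Z,10R)-10-[(tert-butyldimethylsilyl)oxy]-4,8-dimethyl-6-[(4-nitrobenzoyl)oxy]-2-[(triethylsilyl)oxy]cyclodeca-3,7-dien-1-yl]acetate | O=C(O[C@@H]1/C=C(/C)C[C@@H](O[Si](C)(C)C(C)(C)C)[C@@H](CC(=O)OC)[C@H](O[Si](CC)(CC)CC)/C=C(/C)C1)c1ccc(cc1)[N+](=O)[O-]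
F10 | step 17 | (2S,6R,7S,8R)-2,8-bis[(tert-butyldimethylsilyl)oxy]-11-hydroxygermacra-1(10)Z,4Z-dien-12,6-olide (C11 epimers) | CC(C)(C)[Si](C)(C)O[C@@H]1/C=C(/C)C[C@@H](O[Si](C)(C)C(C)(C)C)[C@@H]2[C@@H](/C=C(/C)C1)OC(=O)C2O
F11 | step 17 | (2S,6R,7S,8R,11R)-2,8-bis[(tert-butyldimethylsilyl)oxy]-11,13-dihydroxygermacra-1(10)Z,4Z-dien-12,6-olide | CC(C)(C)[Si](C)(C)O[C@@H]1/C=C(/C)C[C@@H](O[Si](C)(C)C(C)(C)C)[C@@H]2[C@@H](/C=C(/C)C1)OC(=O)[C@]2(O)CO
A1 | alternative 1 | methyl 2,8-bis[(tert-butyldimethylsilyl)oxy]-13-chloro-11-hydroxy-5-iodo-6-oxo-5,6-secogermacra-1(10)Z,4Z-dien-12-oate (C2, C7, C8, C11 arranged as in 30) | I/C=C(/C)C[C@H](O[Si](C)(C)C(C)(C)C)/C=C(/C)C[C@@H](O[Si](C)(C)C(C)(C)C)[C@H](C=O)[C@@](O)(CCl)C(=O)OC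
A2 | alternative 1 | (2S,6R,7S,8R,11S)-2,8-bis[(tert-butyldimethylsilyl)oxy]-13-chloro-11-hydroxygermacra-1(10)Z,4Z-dien-12,6-olide (identical with 28) | CC(C)(C)[Si](C)(C)O[C@@H]1/C=C(/C)C[C@@H](O[Si](C)(C)C(C)(C)C)[C@@H]2[C@@H](/C=C(/C)C1)OC(=O)[C@]2(O)CCl
A3 | alternative 2 | eleven-membered cyclic sulfone with SO2 between C4 and C5: 2,8-bis[(tert-butyldimethylsilyl)oxy]-6,12-bis[(4-methoxybenzyl)oxy]-4,5-secogermacra-1(10)Z,11(13)-diene-4,5-diyl sulfone (C4 epimers) | CC(C)(C)[Si](C)(C)O[C@@H]1/C=C(/C)C[C@@H](O[Si](C)(C)C(C)(C)C)[C@H]([C@H](OCc2ccc(OC)cc2)CS(=O)(=O)C(C)C1)C(=C)COCc2ccc(OC)cc2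
A4 | alternative 2 | 2,8-bis[(tert-butyldimethylsilyl)oxy]-6,12-bis[(4-methoxybenzyl)oxy]germacra-1(10)Z,4Z,11(13)-triene (C2, C6, C7, C8 arranged as in 30) | CC(C)(C)[Si](C)(C)O[C@@H]1/C=C(/C)C[C@@H](O[Si](C)(C)C(C)(C)C)[C@H]([C@H](OCc2ccc(OC)cc2)/C=C(/C)C1)C(=C)COCc2ccc(OC)cc2
A5 | alternative 3 | 13-bromo-2-[(tert-butyldimethylsilyl)oxy]-8-oxo-7,8-secogermacra-1(10)Z,4Z,7(11)-trien-12,6-olide (C2 and C6 arranged as in 30) | O=CC/C(C)=C\[C@@H](O[Si](C)(C)C(C)(C)C)C/C(C)=C\[C@H]1OC(=O)C(CBr)=C1
A6 | alternative 3 | (2S,6R,7R,8R)-2-[(tert-butyldimethylsilyl)oxy]-8-hydroxygermacra-1(10)Z,4Z,11(13)-trien-12,6-olide | CC(C)(C)[Si](C)(C)O[C@@H]1/C=C(/C)C[C@@H](O)[C@@H]2[C@@H](/C=C(/C)C1)OC(=O)C2=C
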